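**Plan**

- Flavanone numbering is used (O1, C2, C3, C4, C4a, C5–C8, C8a). The C4 carbonyl is traced back to a C4 methyl ether, and ring C is then cut at O1–C2, C3–C4 and C4–OMe.
- This exposes O1–C8a–C4a–C4 as an oxadiene latent in 2-hydroxy-4-methoxybenzaldehyde (ring A). C2–C3 is the vinyl group of 2-(4-methoxyphenyl)-5-vinylbenzofuran, a styrene whose vinyl-bearing ring carbon is para to the benzofuran oxygen. Trimethyl orthoformate supplies the C4 methoxy group.
- The vinyl group is cut at C=C (Wittig) and the furan ring at its C3a–C3 and O–C2 bonds (alkyne coupling, then cyclisation).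
- Forward: furan ring (step 1), vinyl group (step 2), ring C by a three-component oxa-[4+2] cycloaddition (step 3), C4 oxidation (step 4). Ring A and the anisyl ring are bought.
- Stereochemistry: C2 (S) is set in step 3 by a confined chiral Brønsted acid. The C4 centre made with it is sacrificial and is erased in step 4.

Key step: step 3

Assumption: the sense of induction of the confined acid cannot be predicted with certainty; the catalyst enantiomer found in a test run to give the (2S,4S) series would be used.

**Route**

Step 1
Reactants: 1 4-hydroxy-3-iodobenzaldehyde; 2 4-ethynylanisole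
Product: 4 2-(4-methoxyphenyl)benzofuran-5-carbaldehyde, via alkynylphenol 3 (not isolated)
Conditions: PdCl2(PPh3)2 (2 mol %), CuI (4 mol %), Et3N, degassed DMF, rt then 70 °C
Reagents that add atoms: none
Why: Sonogashira coupling at the aryl iodide should give ortho-alkynylphenol 3, whose phenoxide (made more acidic by the para-formyl group) adds 5-endo-dig to the metal-activated alkyne on warming, a standard tandem coupling–heteroannulation route from ortho-iodophenols to 2-arylbenzofurans that leaves the aldehyde and aryl methyl ether untouched.

Step 2
Reactants: 4 2-(4-methoxyphenyl)benzofuran-5-carbaldehyde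
Product: 5 2-(4-methoxyphenyl)-5-vinylbenzofuran
Conditions: Ph3PCH3Br, KOtBu, THF, 0 °C to rt
Reagents that add atoms: methyltriphenylphosphonium bromide, C[P+](c1ccccc1)(c1ccccc1)c1ccccc1.[Br-]
Why: Wittig methylenation of a non-enolisable aryl aldehyde with the non-stabilised ylide made in the flask is reliable and spares the benzofuran and methyl ether; the electron-rich styrene is stored cold with a trace of BHT and used promptly.

Step 3
Reactants: 6 2-hydroxy-4-methoxybenzaldehyde (1.2 equiv); 7 trimethyl orthoformate (1.5 equiv); 5 2-(4-methoxyphenyl)-5-vinylbenzofuran (added slowly)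
Product: 10 (2S,4S)-4,7-dimethoxy-2-[2-(4-methoxyphenyl)benzofuran-5-yl]chroman (2,4-cis), via dimethyl acetal 8 (not isolated), via oxocarbenium ion 9 (not isolated)
Conditions: IDPi (confined imidodiphosphorimidate Brønsted acid, 5 mol %, the enantiomer that gives the (2S,4S)-chroman), 5 Å MS, CH2Cl2, −40 °C; Et3N quench at −40 °C
Reagents that add atoms: none
Why: Proposed new method: the chiral acid should convert 6 and 7 into acetal 8 and ionise it to oxocarbenium ion 9 (a protonated 4-methoxy ortho-quinone methide) held in a confined chiral ion pair; the vinyl terminus of 5 then adds to the carbenium carbon (C3–C4) while the phenol oxygen captures the developing C2 benzylic cation (O1–C2), a concerted but asynchronous inverse-demand oxa-Diels–Alder reaction. The closest known reactions are the racemic acid-catalysed salicylaldehyde–orthoformate–styrene [4+2] route to 2-aryl-4-alkoxychromans and the confined-acid-catalysed asymmetric cycloadditions of ortho-quinone methides and of simple styrenes with cationic heterodienes. Ring C closes as the six-membered ring of a [4+2] cycloaddition (a 6-endo capture of the benzylic cation by the phenol oxygen if the process is stepwise). C4 is set by the face of the oxocarbenium left open by the chiral anion, and C2 by the endo approach of the aryl group inside the pocket, which places the aryl and OMe groups cis and so gives the (2S,4S) isomer. The step needs enantiofacial control, cis selectivity (a trans isomer from the exo mode would carry the opposite C2 configuration into the ketone, so any minor diastereomer is removed before step 4) and attack by the vinyl group instead of benzofuran C3. The confined anion and low temperature should secure the first two, and the unhindered vinyl terminus, activated by para-oxygen donation, should outcompete C3, which is flanked by the aryl group.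

Step 4
Reactants: 10 (2S,4S)-4,7-dimethoxy-2-[2-(4-methoxyphenyl)benzofuran-5-yl]chroman
Product: 12 (S)-7-methoxy-2-[2-(4-methoxyphenyl)benzofuran-5-yl]chroman-4-one, via methyl hemiketal 11 (not isolated)
Conditions: DDQ (1.2 equiv), CH2Cl2/pH 7 phosphate buffer (10:1), 0 °C to rt
Reagents that add atoms: water, O
Why: DDQ oxidation of a para-methoxybenzylic ether (the reaction type behind oxidative PMB-ether cleavage and C4 functionalisation of flavans) should abstract the pseudo-axial C4 hydride, activated by the 7-OMe group, O1 and the C4 methoxy oxygen, and water then gives hemiketal 11, which loses methanol to the ketone, while the less hydridic C2–H and the buffered, non-basic medium should keep the C2 centre intact.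

**Compound list**

1 | 4-hydroxy-3-iodobenzaldehyde | O=Cc1ccc(O)c(I)c1 | starting material
2 | 4-ethynylanisole | C#Cc1ccc(OC)cc1 | starting material
3 | 4-hydroxy-3-[(4-methoxyphenyl)ethynyl]benzaldehyde (formed in the flask, step 1) | COc1ccc(C#Cc2cc(C=O)ccc2O)cc1 | intermediate
4 | 2-(4-methoxyphenyl)benzofuran-5-carbaldehyde | COc1ccc(-c2cc3cc(C=O)ccc3o2)cc1 | intermediate
5 | 2-(4-methoxyphenyl)-5-vinylbenzofuran | C=Cc1ccc2oc(-c3ccc(OC)cc3)cc2c1 | intermediate
6 | 2-hydroxy-4-methoxybenzaldehyde | COc1ccc(C=O)c(O)c1 | starting material
7 | trimethyl orthoformate | COC(OC)OC | starting material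
8 | 2-(dimethoxymethyl)-5-methoxyphenol (formed in the flask, step 3) | COc1ccc(C(OC)OC)c(O)c1 | intermediate
9 | [(2-hydroxy-4-methoxyphenyl)methylidene](methyl)oxonium, the protonated ortho-quinone methide, paired with the chiral anion (formed in the flask, step 3) | COc1ccc(C=[O+]C)c(O)c1 | intermediate
10 | (2S,4S)-4,7-dimethoxy-2-[2-(4-methoxyphenyl)benzofuran-5-yl]chroman (2,4-cis) | COc1ccc(-c2cc3cc([C@@H]4C[C@H](OC)c5ccc(OC)cc5O4)ccc3o2)cc1 | intermediate
11 | (2S)-4,7-dimethoxy-2-[2-(4-methoxyphenyl)benzofuran-5-yl]chroman-4-ol, C4 unassigned (formed in the flask, step 4) | COc1ccc(-c2cc3cc([C@@H]4CC(O)(OC)c5ccc(OC)cc5O4)ccc3o2)cc1 | intermediate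
12 | (S)-7-methoxy-2-[2-(4-methoxyphenyl)benzofuran-5-yl]chroman-4-one | COc1ccc(-c2cc3cc([C@@H]4CC(=O)c5ccc(OC)cc5O4)ccc3o2)cc1 | target

**Step count and risks**

Total steps: 4. Longest linear sequence: 4 (1 → 4 → 5 → 10 → 12); 2, 6 and 7 are bought and enter in steps 1 and 3.

Steps most likely to fail:

1. Step 3 (the step carrying the new method). Possible failures are poor enantiofacial discrimination in the ion pair, acid-induced oligomerisation of the electron-rich vinylarene, Friedel–Crafts alkylation at benzofuran C3, and erosion by reversible ionisation at C2 or C4. The fallback uses known chemistry and sets out from 4-ethynylanisole 2. Sonogashira coupling–cyclisation with 4-bromo-2-iodophenol F1 (reaction at the C–I bond only) would give 5-bromo-2-(4-methoxyphenyl)benzofuran F2. Bromine–lithium exchange (n-BuLi, THF, −78 °C), triisopropyl borate and acidic work-up would give [2-(4-methoxyphenyl)benzofuran-5-yl]boronic acid F3. A palladium(II)/chiral pyridine–oxazoline (t-BuPyOx)-catalysed asymmetric conjugate addition of F3 to 7-methoxy-4H-chromen-4-one F4 (Pd(OCOCF3)2, NH4PF6, water, 1,2-dichloroethane, 60 °C, ligand enantiomer chosen for the S product) would give the flavanone directly. The route is rejoined at 12.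

2. Step 4. Possible failures are competing hydride abstraction at C2, onward dehydrogenation towards the flavone, unproductive charge-transfer consumption of DDQ by the arylbenzofuran, and loss of C2 integrity by ring opening. The fallback sets out from 10. Aqueous acid solvolysis of the activated benzylic ether (cat. TsOH, MeCN/H2O, rt) should give (2S)-7-methoxy-2-[2-(4-methoxyphenyl)benzofuran-5-yl]chroman-4-ol F5 as a C4 epimer mixture, which is of no consequence. Dess–Martin oxidation (NaHCO3-buffered, CH2Cl2) would then return to the route at 12.

3. Step 1. Possible failures are stalling at the uncyclised alkyne because the phenoxide is deactivated by the formyl group, oxidative homocoupling of the alkyne, and catalyst inhibition by the free phenol. The fallback sets out from 1. Acetylation (Ac2O, pyridine) would give 4-formyl-2-iodophenyl acetate F6, and Sonogashira coupling with 2 at rt would give 4-formyl-2-[(4-methoxyphenyl)ethynyl]phenyl acetate F7. Methanolysis (K2CO3, MeOH) would release phenol 3 as a discrete compound, which is closed in a separate π-acid-catalysed 5-endo-dig hydroalkoxylation (cat. AuCl3 or CuI, MeCN or DMF). The route is rejoined at 4.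

**Further compounds**

F1 | step 3 | 4-bromo-2-iodophenol | Oc1ccc(Br)cc1I
F2 | step 3 | 5-bromo-2-(4-methoxyphenyl)benzofuran | COc1ccc(-c2cc3cc(Br)ccc3o2)cc1
F3 | step 3 | [2-(4-methoxyphenyl)benzofuran-5-yl]boronic acid | COc1ccc(-c2cc3cc(B(O)O)ccc3o2)cc1
F4 | step 3 | 7-methoxy-4H-chromen-4-one | COc1ccc2c(c1)occc2=O
F5 | step 4 | (2S)-7-methoxy-2-[2-(4-methoxyphenyl)benzofuran-5-yl]chroman-4-ol (C4 epimer mixture) | COc1ccc(-c2cc3cc([C@@H]4CC(O)c5ccc(OC)cc5O4)ccc3o2)cc1
F6 | step 1 | 4-formyl-2-iodophenyl acetate | CC(=O)Oc1ccc(C=O)cc1I
F7 | step 1 | 4-formyl-2-[(4-methoxyphenyl)ethynyl]phenyl acetate | COc1ccc(C#Cc2cc(C=O)ccc2OC(C)=O)cc1
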